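Ring C is taken apart at O1–C8a, C4–C4a and O1–C2 at once. The feature used is that C8a and C4a are adjacent ring A carbons carrying O1 and the C4 acyl carbon, with the C5 oxygen next to C4a. This is the exact imprint of a carboxylate adding to a 3-oxygenated benzyne. One fluoride-triggered operation inserts 3,5-bis(methoxymethoxy)benzyne into the carboxyl C–O bond of a complete ring B 2-aryl-3-methoxyacrylic acid, and the released phenoxide then displaces methoxide at C2. The precursors are an o-silylaryl triflate from phloroglucinol and the MOM-protected acid, whose prenyl and 1,1-dimethylallyl groups come from two regiochemically forced Claisen rearrangements.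

Key step: step 14

Remarks on the chemistry
- MOM = methoxymethyl. Isoflavone numbering is used, and primed locants (C1'–C6') denote ring B in the ring B intermediates as well.
- The target has no stereocentre. Assumption: the alkene geometry of the β-methoxyacrylate ester and acid has no bearing on ring closure, because C2 becomes tetrahedral during the addition–elimination. The E isomer, the usual outcome of the enolate methylation, is drawn.
- The 3'-prenyl group is delivered from O2', where C3' is the only free ortho carbon. An ether on O4' would have both C3' and C5' free. The 5'-(1,1-dimethylallyl) group is delivered afterwards from O4', when C3' is already filled.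

Step 1
Reactants: 1 phloroglucinol
Product: 2 3,5-bis(methoxymethoxy)phenol
Conditions: MOMCl (2 equiv), i-Pr2NEt, DMF, 0 °C → rt
Reagents that add atoms: chloromethyl methyl ether (MOMCl), COCCl
Why: Williamson-type O-alkylation of the symmetric triol with two equivalents of a hard chloromethyl ether, in which all three hydroxyls are equivalent so that only the degree of alkylation has to be controlled, and the accompanying mono- and tris-ethers can be separated and recycled on this cheap material.

Step 2
Reactants: 2 3,5-bis(methoxymethoxy)phenol
Product: 3 2-bromo-3,5-bis(methoxymethoxy)phenol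
Conditions: NBS (1 equiv), i-Pr2NH (cat.), CH2Cl2, −78 → 0 °C
Reagents that add atoms: N-bromosuccinimide, O=C1CCC(=O)N1Br
Why: Electrophilic aromatic bromination in which the two equivalent positions ortho to the free hydroxyl are less crowded than the carbon between the two MOM ethers and are further favoured by amine-mediated, hydrogen-bond-directed ortho delivery of bromine, while low temperature and one equivalent of NBS hold back dibromination.

Step 3
Reactants: 3 2-bromo-3,5-bis(methoxymethoxy)phenol
Product: 4 [2-bromo-3,5-bis(methoxymethoxy)phenoxy]trimethylsilane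
Conditions: (Me3Si)2NH, THF, 65 °C; evaporation, used crude
Reagents that add atoms: hexamethyldisilazane, C[Si](C)(C)N[Si](C)(C)C
Why: O-silylation of a phenol with hexamethyldisilazane, which releases only ammonia so that the moisture-sensitive silyl ether can be carried on after evaporation.

Step 4
Reactants: 4 [2-bromo-3,5-bis(methoxymethoxy)phenoxy]trimethylsilane
Product: 6 3,5-bis(methoxymethoxy)-2-(trimethylsilyl)phenyl trifluoromethanesulfonate, via lithium 2-silylphenolate 5 (not isolated)
Conditions: n-BuLi, THF, −78 °C; then Tf2O, −78 → 0 °C
Reagents that add atoms: trifluoromethanesulfonic anhydride, O=S(=O)(OS(=O)(=O)C(F)(F)F)C(F)(F)F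
Why: Bromine–lithium exchange followed by retro-Brook (O-to-C 1,3-silyl) migration puts silicon on the carbon that carried bromine and frees phenolate 5 for triflation in the same flask, the exchange at −78 °C being much faster than MOM-directed ring lithiation.

Step 5
Reactants: 7 2,4-dihydroxyphenylacetic acid
Product: 8 methyl 2-(2,4-dihydroxyphenyl)acetate
Conditions: MeOH, H2SO4 (cat.), reflux
Reagents that add atoms: methanol, CO
Why: Fischer esterification, in which the large excess of methanol keeps the competing benzofuranone lactone open.

Step 6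
Reactants: 8 methyl 2-(2,4-dihydroxyphenyl)acetate; 9 prenyl bromide (1-bromo-3-methylbut-2-ene)
Product: 10 methyl 2-[2-hydroxy-4-(3-methylbut-2-enyloxy)phenyl]acetate
Conditions: 9 (1 equiv), K2CO3, acetone, rt
Reagents that add atoms: none
Why: Williamson ether synthesis in which one equivalent of bromide and a weak base should alkylate the exposed 4-OH ahead of the 2-OH, which is flanked by the side chain and hydrogen-bonded to its ester carbonyl.

Step 7
Reactants: 10 methyl 2-[2-hydroxy-4-(3-methylbut-2-enyloxy)phenyl]acetate; 11 3-chloro-3-methylbut-1-yne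
Product: 12 methyl 2-[2-(2-methylbut-3-yn-2-yloxy)-4-(3-methylbut-2-enyloxy)phenyl]acetate
Conditions: CuCl2·2H2O (cat.), DBU, MeCN, 0 °C → rt
Reagents that add atoms: none
Why: Copper-catalysed propargylic substitution (O-alkylation through a copper acetylide-stabilised tertiary cation equivalent), the standard entry to aryl 1,1-dimethylpropargyl ethers, applied here to the only hydroxyl left.

Step 8
Reactants: 12 methyl 2-[2-(2-methylbut-3-yn-2-yloxy)-4-(3-methylbut-2-enyloxy)phenyl]acetate
Product: 13 methyl 2-[2-(2-methylbut-3-en-2-yloxy)-4-(3-methylbut-2-enyloxy)phenyl]acetate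
Conditions: H2 (1 atm), Pd/CaCO3 poisoned with Pb(OAc)2, quinoline, EtOAc, rt; filtered, used crude
Reagents that add atoms: none
Why: Lindlar semihydrogenation stops at the terminal alkene, and the poisoned catalyst leaves the trisubstituted prenyl double bond and both allylic C–O bonds untouched.

Step 9
Reactants: 13 methyl 2-[2-(2-methylbut-3-en-2-yloxy)-4-(3-methylbut-2-enyloxy)phenyl]acetate
Product: 15 methyl 2-[2-(methoxymethoxy)-3-(3-methylbut-2-enyl)-4-(3-methylbut-2-enyloxy)phenyl]acetate, via o-prenylphenol 14 (not isolated)
Conditions: toluene, 110 °C; then i-Pr2NEt, MOMCl, 0 → 50 °C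
Reagents that add atoms: chloromethyl methyl ether (MOMCl), COCCl
Why: Aromatic Claisen rearrangement with allyl inversion, in which the tertiary ether on O2' shifts at a temperature at which the primary prenyl ether on O4' is inert, the direct shift to free C3' with fast tautomerisation is the lowest pathway because the other ortho carbon C1' is substituted, and phenol 14 is capped at once as its MOM ether so that it can later neither lactonise onto the ester nor add to the new prenyl group.

Step 10
Reactants: 15 methyl 2-[2-(methoxymethoxy)-3-(3-methylbut-2-enyl)-4-(3-methylbut-2-enyloxy)phenyl]acetate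
Product: 16 methyl 2-[4-hydroxy-2-(methoxymethoxy)-5-(2-methylbut-3-en-2-yl)-3-(3-methylbut-2-enyl)phenyl]acetate
Conditions: PhNEt2, 200 °C, sealed tube, Ar
Reagents that add atoms: none
Why: Aromatic Claisen rearrangement with allyl inversion turns the O4' prenyl ether into a C-bound 1,1-dimethylallyl group, and since C3' is filled and the para carbon C1' is substituted, C5' is the only position at which the dienone can rearomatise, while the basic solvent holds back acid-catalysed ring closure of the new phenol.

Step 11
Reactants: 16 methyl 2-[4-hydroxy-2-(methoxymethoxy)-5-(2-methylbut-3-en-2-yl)-3-(3-methylbut-2-enyl)phenyl]acetate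
Product: 17 methyl 2-[2,4-bis(methoxymethoxy)-5-(2-methylbut-3-en-2-yl)-3-(3-methylbut-2-enyl)phenyl]acetate
Conditions: NaH (1.1 equiv), MOMCl, THF–DMF, 0 °C → rt
Reagents that add atoms: chloromethyl methyl ether (MOMCl), COCCl
Why: Williamson-type alkylation of the preformed sodium phenolate, chosen because the hydroxyl is flanked on both sides, with about one equivalent of NaH deprotonating the phenol well before the ester α-position.

Step 12
Reactants: 17 methyl 2-[2,4-bis(methoxymethoxy)-5-(2-methylbut-3-en-2-yl)-3-(3-methylbut-2-enyl)phenyl]acetate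
Product: 19 methyl (E)-3-methoxy-2-[2,4-bis(methoxymethoxy)-5-(2-methylbut-3-en-2-yl)-3-(3-methylbut-2-enyl)phenyl]acrylate, via sodium hydroxymethylene enolate 18 (not isolated)
Conditions: NaH, HCO2Me, DMF, 0 °C → rt; then Me2SO4, rt
Reagents that add atoms: methyl formate, COC=O; dimethyl sulfate, COS(=O)(=O)OC
Why: Crossed Claisen condensation of the arylacetate enolate with non-enolisable methyl formate gives the stabilised enolate 18, whose O-methylation by the hard electrophile Me2SO4 in DMF is the standard route to (E)-β-methoxyacrylates, and every other group present is stable to base.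

Step 13
Reactants: 19 methyl (E)-3-methoxy-2-[2,4-bis(methoxymethoxy)-5-(2-methylbut-3-en-2-yl)-3-(3-methylbut-2-enyl)phenyl]acrylate
Product: 20 (E)-3-methoxy-2-[2,4-bis(methoxymethoxy)-5-(2-methylbut-3-en-2-yl)-3-(3-methylbut-2-enyl)phenyl]acrylic acid
Conditions: LiOH, THF–MeOH–H2O, 50 °C; then 1 M HCl to pH 4, 0 °C
Reagents that add atoms: lithium hydroxide, [Li+].[OH-]
Why: Ester saponification by acyl–oxygen cleavage, in which methanol as cosolvent makes any addition–elimination at the β-carbon degenerate, the MOM ethers are inert to base, and brief cold acidification to pH 4 spares the acetals and the enol ether.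

Step 14
Reactants: 6 3,5-bis(methoxymethoxy)-2-(trimethylsilyl)phenyl trifluoromethanesulfonate; 20 (E)-3-methoxy-2-[2,4-bis(methoxymethoxy)-5-(2-methylbut-3-en-2-yl)-3-(3-methylbut-2-enyl)phenyl]acrylic acid
Product: 23 5,7,2',4'-tetra-O-methoxymethyl derivative of the target, via 3,5-bis(methoxymethoxy)benzyne 21 (not isolated), via caesium o-acylphenolate 22 (not isolated)
Conditions: 20 (1 equiv), 6 (1.8 equiv), CsF (5 equiv), THF, 125 °C, sealed tube
Reagents that add atoms: none
Why: Fluoride attacks silicon in 6 and triflate leaves to give aryne 21; the caesium carboxylate of 20 adds through oxygen, the resulting aryl anion attacks its own ester carbonyl to form a four-membered benzoxete alkoxide, and opening of that ring gives o-acylphenolate 22 (net insertion into the carboxyl C–O bond, forming C8a–O1 and C4a–C4). The closest known reaction type is the CsF/THF insertion of arynes into carboxylic acids, which gives o-hydroxyaryl ketones and, with unsaturated or o-haloaryl acids, runs on in the same flask to chromanones, flavones and xanthones. Ring C, the only ring formed, closes by 6-endo-trig oxa-Michael addition of O1 to C2 of the β-methoxy enone followed by E1cB loss of methoxide (O1–C2), so the alkene geometry of 20 is irrelevant and no stereocentre is created. The step needs regioselective addition to the unsymmetrical aryne, which is secured by the σ-withdrawing MOM-oxy group at C5 directly beside the triple bond: it distorts the aryne so that the nucleophile attacks the remote carbon (C8a) and the charge develops at C4a next to that oxygen. It also needs the acyl shift to outrun both protonation of the aryl anion and conjugate attack at C2, which the aprotic, weakly polar medium, excess CsF as HF scavenger and the preferred Z conformation of the aryl ester (C2 held away from the carbanion) should secure. Prenyl, 1,1-dimethylallyl and MOM groups are inert to fluoride and to 125 °C in the absence of acid.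

Step 15
Reactants: 23 5,7,2',4'-tetra-O-methoxymethyl derivative of the target
Product: 24 target
Conditions: conc. aq. HCl (about 0.3 M final), MeOH–THF, 40 °C, stopped at full conversion
Reagents that add atoms: none
Why: Acid-catalysed transacetalisation of the four aryl MOM ethers to dimethoxymethane, a standard last step for prenylated polyphenols because dilute HCl in methanol cleaves the acetals much faster than it protonates the trisubstituted or the terminal alkene.

Compound list
1 | phloroglucinol (benzene-1,3,5-triol) | Oc1cc(O)cc(O)c1 | starting material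
2 | 3,5-bis(methoxymethoxy)phenol | COCOc1cc(O)cc(OCOC)c1 | intermediate
3 | 2-bromo-3,5-bis(methoxymethoxy)phenol | COCOc1cc(O)c(Br)c(OCOC)c1 | intermediate
4 | [2-bromo-3,5-bis(methoxymethoxy)phenoxy]trimethylsilane | COCOc1cc(O[Si](C)(C)C)c(Br)c(OCOC)c1 | intermediate
5 | lithium 3,5-bis(methoxymethoxy)-2-(trimethylsilyl)phenolate | COCOc1cc([O-])c([Si](C)(C)C)c(OCOC)c1.[Li+] | intermediate
6 | 3,5-bis(methoxymethoxy)-2-(trimethylsilyl)phenyl trifluoromethanesulfonate | COCOc1cc(OCOC)c([Si](C)(C)C)c(OS(=O)(=O)C(F)(F)F)c1 | intermediate
7 | 2,4-dihydroxyphenylacetic acid | O=C(O)Cc1ccc(O)cc1O | starting material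
8 | methyl 2-(2,4-dihydroxyphenyl)acetate | COC(=O)Cc1ccc(O)cc1O | intermediate
9 | prenyl bromide (1-bromo-3-methylbut-2-ene) | CC(C)=CCBr | starting material
10 | methyl 2-[2-hydroxy-4-(3-methylbut-2-enyloxy)phenyl]acetate | COC(=O)Cc1ccc(OCC=C(C)C)cc1O | intermediate
11 | 3-chloro-3-methylbut-1-yne | C#CC(C)(C)Cl | starting material
12 | methyl 2-[2-(2-methylbut-3-yn-2-yloxy)-4-(3-methylbut-2-enyloxy)phenyl]acetate | COC(=O)Cc1ccc(OCC=C(C)C)cc1OC(C)(C)C#C | intermediate
13 | methyl 2-[2-(2-methylbut-3-en-2-yloxy)-4-(3-methylbut-2-enyloxy)phenyl]acetate | COC(=O)Cc1ccc(OCC=C(C)C)cc1OC(C)(C)C=C | intermediate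
14 | methyl 2-[2-hydroxy-3-(3-methylbut-2-enyl)-4-(3-methylbut-2-enyloxy)phenyl]acetate | COC(=O)Cc1ccc(OCC=C(C)C)c(CC=C(C)C)c1O | intermediate
15 | methyl 2-[2-(methoxymethoxy)-3-(3-methylbut-2-enyl)-4-(3-methylbut-2-enyloxy)phenyl]acetate | COC(=O)Cc1ccc(OCC=C(C)C)c(CC=C(C)C)c1OCOC | intermediate
16 | methyl 2-[4-hydroxy-2-(methoxymethoxy)-5-(2-methylbut-3-en-2-yl)-3-(3-methylbut-2-enyl)phenyl]acetate | COC(=O)Cc1cc(C(C)(C)C=C)c(O)c(CC=C(C)C)c1OCOC | intermediate
17 | methyl 2-[2,4-bis(methoxymethoxy)-5-(2-methylbut-3-en-2-yl)-3-(3-methylbut-2-enyl)phenyl]acetate | COC(=O)Cc1cc(C(C)(C)C=C)c(OCOC)c(CC=C(C)C)c1OCOC | intermediate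
18 | sodium enolate of methyl 3-oxo-2-arylpropanoate (aryl as in 17; configurationally labile) | COC(=O)C(=C[O-])c1cc(C(C)(C)C=C)c(OCOC)c(CC=C(C)C)c1OCOC.[Na+] | intermediate
19 | methyl (E)-3-methoxy-2-[2,4-bis(methoxymethoxy)-5-(2-methylbut-3-en-2-yl)-3-(3-methylbut-2-enyl)phenyl]acrylate | CO/C=C(/C(=O)OC)c1cc(C(C)(C)C=C)c(OCOC)c(CC=C(C)C)c1OCOC | intermediate
20 | (E)-3-methoxy-2-[2,4-bis(methoxymethoxy)-5-(2-methylbut-3-en-2-yl)-3-(3-methylbut-2-enyl)phenyl]acrylic acid | CO/C=C(/C(=O)O)c1cc(C(C)(C)C=C)c(OCOC)c(CC=C(C)C)c1OCOC | intermediate
21 | 3,5-bis(methoxymethoxy)benzyne | COCOC1=CC(OCOC)=CC#C1 | intermediate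
22 | caesium 2-[(E)-3-methoxy-2-arylacryloyl]-3,5-bis(methoxymethoxy)phenolate (aryl as in 20) | CO/C=C(/C(=O)c1c([O-])cc(OCOC)cc1OCOC)c1cc(C(C)(C)C=C)c(OCOC)c(CC=C(C)C)c1OCOC.[Cs+] | intermediate
23 | 5,7,2',4'-tetra-O-methoxymethyl derivative of the target | C=CC(C)(C)c1cc(-c2coc3cc(OCOC)cc(OCOC)c3c2=O)c(OCOC)c(CC=C(C)C)c1OCOC | intermediate
24 | 5,7,2',4'-tetrahydroxy-3'-(3-methylbut-2-enyl)-5'-(2-methylbut-3-en-2-yl)isoflavone | C=CC(C)(C)c1cc(-c2coc3cc(O)cc(O)c3c2=O)c(O)c(CC=C(C)C)c1O | target

Total step count: 15.
Longest linear sequence: 11 steps (steps 5–15, from 7). The aryne precursor is a four-step side branch (steps 1–4).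

Steps most likely to fail

1. Step 14 (aryne insertion and annulation).
- What may go wrong: protonation of the aryl anion before the acyl shift, so that the reaction stops at plain O-arylation.
- What may go wrong: conjugate capture at C2 in place of carbonyl attack.
- What may go wrong: consumption of the aryne by an ene reaction with the prenyl group, or by the methanol that is released.
- Fallback: the same ortho-acyloxy aryl anion is generated without an aryne. The fallback sets out from acid 20 and bromophenol 3. Steglich esterification (EDC·HCl, DMAP, CH2Cl2, rt) should give the 2-bromo-3,5-bis(methoxymethoxy)phenyl ester F1. Bromine–lithium exchange (n-BuLi, THF, −95 °C) then triggers an anionic Fries-type O-to-C acyl migration to the lithium o-acylphenolate F2. On warming, this closes ring C by the same addition–elimination and comes back to the route at 23. The position of the bromine atom fixes the regiochemistry.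

2. Step 10 (prenyl ether Claisen rearrangement at 200 °C).
- What may go wrong: further thermal reorganisation of the liberated phenol (abnormal Claisen isomerisation of the 1,1-dimethylallyl group).
- What may go wrong: ring closure of the phenol onto either side chain.
- What may go wrong: cleavage of the ether with loss of isoprene.
- Fallback: the rearrangement is run with acylative capture, so that the free phenol never exists at high temperature. The fallback sets out from 15. Heating with Ac2O and NaOAc in PhNEt2 at 200 °C should give the aryl acetate F3. Mild methanolysis (K2CO3, MeOH, rt), which is degenerate for the methyl ester, returns to the route at 16.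

3. Step 15 (global MOM removal).
- What may go wrong: acid-induced addition of the freed 2'- or 4'-hydroxyl to the prenyl or the 1,1-dimethylallyl double bond before the last acetal has been cleaved.
- Fallback: protic acid is avoided by trans-protection. The fallback sets out from 23. TMSOTf and 2,2'-bipyridyl in MeCN (0 °C → rt) should convert the aryl MOM ethers under buffered conditions into the tetrakis(trimethylsilyl) ether F4. This is hydrolysed by added water at neutral pH and reaches the route again at 24.

Further compounds
F1 | step 14 | 2-bromo-3,5-bis(methoxymethoxy)phenyl (E)-3-methoxy-2-[2,4-bis(methoxymethoxy)-5-(2-methylbut-3-en-2-yl)-3-(3-methylbut-2-enyl)phenyl]acrylate | CO/C=C(/C(=O)Oc1cc(OCOC)cc(OCOC)c1Br)c1cc(C(C)(C)C=C)c(OCOC)c(CC=C(C)C)c1OCOC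
F2 | step 14 | lithium 2-[(E)-3-methoxy-2-arylacryloyl]-3,5-bis(methoxymethoxy)phenolate (aryl as in 20) | CO/C=C(/C(=O)c1c([O-])cc(OCOC)cc1OCOC)c1cc(C(C)(C)C=C)c(OCOC)c(CC=C(C)C)c1OCOC.[Li+]
F3 | step 10 | methyl 2-[4-acetoxy-2-(methoxymethoxy)-5-(2-methylbut-3-en-2-yl)-3-(3-methylbut-2-enyl)phenyl]acetate | COC(=O)Cc1cc(C(C)(C)C=C)c(OC(C)=O)c(CC=C(C)C)c1OCOC
F4 | step 15 | 5,7,2',4'-tetrakis-O-(trimethylsilyl) derivative of the target | C=CC(C)(C)c1cc(-c2coc3cc(O[Si](C)(C)C)cc(O[Si](C)(C)C)c3c2=O)c(O[Si](C)(C)C)c(CC=C(C)C)c1O[Si](C)(C)C
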